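If the dissolved partner stays close to its saturation value, you can reckon the end of this flask from a single number, so start with the test of that condition.

    substrate + partner ⇌ target (K1 = 1960 L mol⁻¹, k1 = 86.0 L mol⁻¹ s⁻¹)
    substrate + partner ⇌ isomer of the product (K2 = 1520 L mol⁻¹, k2 = 50.6 L mol⁻¹ s⁻¹)
    gas ⇌ partner, rate k3*(csat - [partner]) (k3 = 11.5 s⁻¹, csat = 1.9 mM)

substrate 0.0050 M; gas 1.9 mM (held); time 4.0 min

- which holds at 4.0 min: what has brought the reaction to rest, or that it has not come to rest (forward and back rates have come level / all of the substrate has reacted / it is still moving)
- how much of the substrate has reacted by 4.0 min
- how much target there is at 4.0 min, in percent of the substrate charged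
- how much isomer of the product there is at 4.0 min, in percent of the substrate charged

- at the start none of partner is dissolved
- the reaction counts as stopped when no species that holds the substrate changes by six tenths of a point or more over the second half of the time
- run time (flask): 4.0 min

- Turn the question round: two things could keep this flask moving at 4.0 min, partner lagging well below saturation, or steps too slow for the time.
- Take the partner first. With the whole charge unreacted, the substrate uses up partner at 0.683 s⁻¹, a pseudo-first-order rate, while the gas refills it faster, at 11.5 s⁻¹. So the first answer is a dip of 5.94% below saturation.
- That dip slows the uptake a little. Put it back in and go round once more: 5.59%.
- Now the time. The slower way back is from the isomer of the product, with one turnover in 30.0 s. You have 8.00 of those in this flask, so I expect forward and back rates to be level.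
- At that point, with the partner at saturation, target plus isomer of the product over substrate equals the sum of the two equilibrium constants times the saturation concentration. Call this the balance number, 6.61. The substrate charge does not appear in it.
- My reckoning leaves 13.1% of the substrate free, so it does not run out. Conversion is 86.9%, with 48.9% target and 37.9% isomer of the product.
- The forecast says forward and back rates have come level, with 86.9% conversion, 48.9% target and 37.9% isomer of the product, holding that “the dissolved partner sits at essentially saturation”.
- The simulation gives forward and back rates have come level, with 86.9% conversion, 48.9% target and 37.9% isomer of the product.
- In this flask, target plus isomer of the product over substrate stands at 6.63, against a balance number of 6.61. Now charge a neighbour with 0.0085 M of substrate. Its balance number stays 6.61, so you again expect 13.1% left, provided the partner holds. Its uptake starts at 1.16 s⁻¹, still slower than the refill at 11.5 s⁻¹, for a first dip of 10.1%. At 4.00 min the neighbour holds 0.00190 M of partner and 13% of its substrate, with 48.9% target and 37.9% isomer of the product.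

(The numbers are assumed, and the outcome is calculated.)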